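**Strategy**

The route rests on disconnecting ring B at C5–C6 and C7–C7a. It exploits the cis relationship of the C7 carboxyl carbon and the dienyl carbon C1' on the adjacent quaternary carbons C7 and C6 of ring B: tied together as a γ-lactone acetal, they turn a tetrasubstituted 5-menthyloxybutenolide into the dienophile. A single [4+2] cycloaddition with a 1-amino-3-siloxybutadiene closes ring B, sets both quaternary stereocentres in absolute terms (diene anti to the menthyloxy group) and leaves a C3a=C7a enone on which ring A is annulated. The C4 ketone later becomes the C4 methyl alkene; the lactone acetal is opened to the acid and the aldehyde that carries the diene.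

Key step: step 4

Numbering: atom labels follow the indene numbering of the target (C1 = ethyl-bearing alkene carbon of ring A, C7 = carboxyl-bearing carbon of ring B, C1' = first dienyl carbon on C6). β is the face of ring B that carries the C7 carboxyl carbon, α the other face.

Assumption: both C5 epimers of acetal 5 form and interconvert under acid; the (5S)-epimer is taken to be separable by crystallisation or chromatography and the (5R)-epimer is returned to the equilibration.

Assumption: the sense of induction of the iridium phosphoramidite catalyst in step 7 is taken from its behaviour with other carbon nucleophiles; should the C3 epimer predominate, the mirror-image ligand is used.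

**Route**

Step 1
Reactants: 1 pyruvic acid; 2 butanal
Product: 3 4-ethyl-5-hydroxy-3-methylfuran-2(5H)-one (racemic lactol)
Conditions: morpholine (1 equiv), dioxane/H2O, 2 added slowly to excess 1, 25 → 100 °C; then 6 M HCl, 100 °C
Reagents that add atoms: none
Why: Amine-mediated crossed aldol condensation in which the morpholine enamine of 2 attacks the activated keto group of 1, dehydration gives the (Z)-4-oxo-2-enoic acid and this closes to the lactol, the same sequence that turns glyoxylic acid and aldehydes into 4-alkyl-5-hydroxybutenolides; the lactol carbon forms racemic.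

Step 2
Reactants: 3 4-ethyl-5-hydroxy-3-methylfuran-2(5H)-one; 4 (1R,2S,5R)-menthol
Product: 5 (5S)-4-ethyl-3-methyl-5-[(1R,2S,5R)-menthyloxy]furan-2(5H)-one
Conditions: TsOH·H2O (2 mol %), toluene, reflux, azeotropic removal of water; crystallisation (hexane) or chromatography; mother liquor re-equilibrated with TsOH
Reagents that add atoms: none
Why: Acid-catalysed acetalisation of the pseudo-acid through its acyl oxocarbenium ion; the acetal carbon is not controlled in the bond formation but equilibrates under the acid, so the (5S)-epimer is removed and the rest recycled.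

Step 3
Reactants: 6 (E)-4-(dimethylamino)but-3-en-2-one
Product: 8 (E)-3-(tert-butyldimethylsilyloxy)-N,N-dimethylbuta-1,3-dien-1-amine, via sodium dienolate 7 (not isolated)
Conditions: NaN(SiMe3)2, THF, –78 °C; tBuMe2SiCl, –78 °C → 25 °C; distillation
Reagents that add atoms: tert-butyldimethylsilyl chloride, CC(C)(C)[Si](C)(C)Cl
Why: Kinetic deprotonation of the methyl ketone of the vinylogous amide and O-silylation of the cross-conjugated dienolate (silyl enol ether formation), which leaves the (E)-enamine geometry untouched.

Step 4
Reactants: 5 (5S)-menthyloxy butenolide; 8 aminosiloxy diene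
Product: 11 cis-fused lactone acetal cyclohexenone (C4 ketone; C3a=C7a; methyl α and lactone carbonyl β on C7; ethyl α and acetal carbon β on C6), via amino silyl enol ether cycloadduct 9 (not isolated), via β-amino ketone 10 (not isolated)
Conditions: 8 (3 equiv), CH2Cl2 (concentrated), 13 kbar, 40 °C, 72 h; then 1 M HCl, THF, 0 °C
Reagents that add atoms: none
Why: Concerted but asynchronous normal-demand Diels–Alder reaction, in which the HOMO of the doubly donor-substituted diene 8 meets the LUMO of the unsaturated lactone and the CH2 terminus bonds to C6 (β to the lactone carbonyl) ahead of the aminated terminus bonding to C7. Ring B is closed as a six-membered carbocycle by intermolecular [4+2] cycloaddition, suprafacial on both partners, so the cis arrangement of the lactone carbonyl on C7 and the acetal carbon on C6 is carried over from the ring alkene. The absolute configuration of C6 and C7 is set together by the (5S)-acetal carbon, whose menthyloxy group shields one face of the planar butenolide and sends the diene to the other. The regiochemistry that the step needs follows from the single activating carbonyl on C7; the transient C7a centre is erased when dilute acid hydrolyses the silyl enol ether of 9 and dimethylamine leaves 10 by β-elimination to give the C3a=C7a enone. The closest known reactions are cycloadditions of 1-amino-3-siloxybutadienes with α-substituted acrylic dienophiles, which create quaternary carbons, and of 5-alkoxybutenolides, which react anti to the alkoxy group. The fully substituted alkene is the weak point, which the high pressure (negative activation volume) and the excess of the very electron-rich diene address.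

Step 5
Reactants: 11 lactone acetal cyclohexenone; 12 2-bromobut-1-ene
Product: 14 C4 trimethylsilyl enol ether (C3a=C4; but-1-en-2-yl α on C7a), via but-1-en-2-ylmagnesium bromide 13 (not isolated)
Conditions: 12, Mg, THF, 40 °C; then CuBr·SMe2 (20 mol %), Me3SiCl (3 equiv), 11, THF, –78 → –40 °C; Et3N, pentane, filtration
Reagents that add atoms: chlorotrimethylsilane, C[Si](C)(C)Cl
Why: Copper-catalysed conjugate addition of the alkenyl Grignard reagent 13 accelerated by Me3SiCl, which traps the enolate regiospecifically as the C3a=C4 silyl enol ether; the C7a centre should arise by axial attack on the convex α-face, anti to the pseudoaxial lactone carbonyl on C7, through the half-chair in which the ethyl group and not the bulkier acetal carbon on C6 sits 1,3-diaxial to the incoming group.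

Step 6
Reactants: 15 (E)-but-2-en-1-ol
Product: 16 tert-butyl (E)-but-2-en-1-yl carbonate
Conditions: (tBuOCO)2O, Bu4NHSO4 (cat.), 30% aq. NaOH, CH2Cl2, 0 → 25 °C
Reagents that add atoms: di-tert-butyl dicarbonate, CC(C)(C)OC(=O)OC(=O)OC(C)(C)C
Why: Phase-transfer tert-butoxycarbonylation of a primary allylic alcohol (carbonate formation); no stereocentre is involved and the (E)-alkene is untouched.

Step 7
Reactants: 14 trimethylsilyl enol ether; 16 tert-butyl (E)-but-2-en-1-yl carbonate
Product: 17 C4 ketone with (R)-but-3-en-2-yl β on C3a, trans to the but-1-en-2-yl group on C7a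
Conditions: [Ir(cod)Cl]2 (2.5 mol %), O,O'-[(S)-1,1'-binaphthyl-2,2'-diyl] N,N-bis[(S)-1-phenylethyl]phosphoramidite (5 mol %), n-PrNH2 (catalyst activation), CsF (0.4 equiv), ZnF2 (1.5 equiv), 16 (1.5 equiv), DME, 50 °C
Reagents that add atoms: none
Why: Iridium-catalysed allylic alkylation of the fluoride-released enolate of a silyl enol ether, in which the cyclometallated phosphoramidite catalyst directs the nucleophile to the substituted terminus of the π-crotyl complex (branched product) and fixes C3 by catalyst control, while C3a is set trans to the C7a alkenyl group because the electrophile approaches the enolate anti to it; the position of the enolate is defined by 14.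

Step 8
Reactants: 17 diene ketone
Product: 18 trans-fused hydrindenone (ring A closed; C1=C2; C3 methyl α; C3a-H α; C7a-H β)
Conditions: second-generation Grubbs catalyst RuCl2(=CHPh)(PCy3)(H2IMes) (5 mol %), toluene, 60 °C
Reagents that add atoms: none
Why: Ring-closing olefin metathesis between the monosubstituted and the 1,1-disubstituted alkene gives the trisubstituted C1=C2 cyclopentene with loss of ethene; the two side chains are trans-diequatorial on ring B, so ring A closes trans-fused without touching a stereocentre.

Step 9
Reactants: 18 trans-fused hydrindenone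
Product: 20 C4=C5 enol triflate, via potassium enolate 19 (not isolated)
Conditions: 18 added to KN(SiMe3)2 (1.3 equiv), THF, –78 °C; PhNTf2, –78 → 0 °C
Reagents that add atoms: N-phenylbis(trifluoromethanesulfonimide), O=S(=O)(N(c1ccccc1)S(=O)(=O)C(F)(F)F)C(F)(F)F
Why: Kinetic enolisation with the hindered amide base removes a C5 methylene proton and not the ring-fusion C3a methine, as is usual for trans-hydrindan-4-ones, and O-sulfonylation gives the C4=C5 enol triflate (enol triflate formation) with the C3a stereocentre intact.

Step 10
Reactants: 20 enol triflate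
Product: 21 C4-methyl diene lactone acetal (C1=C2 and C4=C5)
Conditions: MeMgBr (1.5 equiv), Fe(acac)3 (5 mol %), THF/NMP, –30 °C, 15 min
Reagents that add atoms: methylmagnesium bromide, C[Mg]Br
Why: Iron-catalysed cross-coupling of an alkenyl triflate with a methyl Grignard reagent, fast at low temperature, so the hindered lactone carbonyl and the acetal are left alone and no stereocentre is touched.

Step 11
Reactants: 21 C4-methyl diene lactone acetal
Product: 23 hydroxy lactone (pseudo-acid; both lactol epimers), via lithium carboxylate aldehyde 22 (not isolated)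
Conditions: LiOH·H2O (5 equiv), dioxane/H2O 3:1, 80 °C; then 1 M HCl, 0 °C, pH 3; menthol recovered
Reagents that add atoms: lithium hydroxide, [Li+].[OH-]
Why: Saponification of the lactone, in which hydroxide adds to the lactone carbonyl, the ring opens and the hemiacetal oxide collapses to the aldehyde with loss of menthoxide, so that the non-enolisable aldehyde carboxylate 22 forms irreversibly and closes to lactol 23 on acidification; base is chosen over aqueous acid to spare the two trisubstituted alkenes.

Step 12
Reactants: 23 hydroxy lactone
Product: 24 allyl ester aldehyde (C7 allyl ester; C6 formyl)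
Conditions: allyl bromide (1.5 equiv), K2CO3 (2 equiv), DMF, 25 °C
Reagents that add atoms: allyl bromide, C=CCBr
Why: O-Alkylation of the carboxylate, the ring-opened anion of the pseudo-acid, with allyl bromide (SN2 esterification) gives the normal ester and frees the aldehyde, which has no α-hydrogen and cannot epimerise or condense.

Step 13
Reactants: 24 allyl ester aldehyde; 25 2-(triphenylphosphoranylidene)propanal
Product: 26 (E)-2-methylpropenal on C6 (allyl ester enal)
Conditions: 25 (3 equiv), toluene, 110 °C, 48 h
Reagents that add atoms: none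
Why: Wittig olefination with a formyl-stabilised ylide, which is (E)-selective for the trisubstituted enal because oxaphosphetane formation is reversible; the neopentyl aldehyde is slow, hence the excess of 25 and the temperature.

Step 14
Reactants: 26 allyl ester enal; 27 diethyl benzylphosphonate
Product: 29 allyl ester of the target, via sodium phosphonate anion 28 (not isolated)
Conditions: 27 (1.5 equiv), NaH, THF, 0 °C; then 26, 0 → 25 °C
Reagents that add atoms: none
Why: Horner–Wadsworth–Emmons olefination of the non-enolisable enal with the benzylic phosphonate anion 28, which is (E)-selective for the styryl alkene as is usual for benzylphosphonates and leaves the hindered ester alone.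

Step 15
Reactants: 29 allyl ester of the target
Product: 30 target acid
Conditions: Pd(PPh3)4 (5 mol %), morpholine (5 equiv), THF, 25 °C; work-up with 1 M HCl
Reagents that add atoms: none
Why: Palladium-catalysed deallylation (Tsuji–Trost allyl transfer to morpholine after oxidative addition of zerovalent palladium to the allyl ester), which does not depend on access to the hindered ester carbonyl and leaves the diene and all stereocentres untouched.

**Compound list**

1 | pyruvic acid | CC(=O)C(=O)O | starting material
2 | butanal | CCCC=O | starting material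
3 | 4-ethyl-5-hydroxy-3-methylfuran-2(5H)-one, racemic lactol | CCC1=C(C)C(=O)OC1O | intermediate
4 | (1R,2S,5R)-menthol | C[C@@H]1CC[C@H]([C@@H](C1)O)C(C)C | starting material
5 | (5S)-4-ethyl-3-methyl-5-{[(1R,2S,5R)-2-isopropyl-5-methylcyclohexyl]oxy}furan-2(5H)-one | CCC1=C(C)C(=O)O[C@@H]1O[C@@H]2C[C@H](C)CC[C@H]2C(C)C | intermediate
6 | (E)-4-(dimethylamino)but-3-en-2-one | CC(=O)/C=C/N(C)C | starting material
7 | sodium (E)-4-(dimethylamino)buta-1,3-dien-2-olate | [Na+].[O-]C(=C)/C=C/N(C)C | intermediate (not isolated)
8 | (E)-3-(tert-butyldimethylsilyloxy)-N,N-dimethylbuta-1,3-dien-1-amine | C=C(O[Si](C)(C)C(C)(C)C)/C=C/N(C)C | intermediate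
9 | cycloadduct: cis-fused lactone acetal with C7a dimethylamino group (either configuration) and C3a=C4 silyl enol ether; C6 and C7 as in 11 | CN(C)C1C=C(O[Si](C)(C)C(C)(C)C)C[C@]2(CC)[C@@H](O[C@@H]3C[C@H](C)CC[C@H]3C(C)C)OC(=O)[C@]12C | intermediate (not isolated)
10 | β-amino ketone: C4 ketone with C7a dimethylamino group; C6 and C7 as in 11 | CN(C)C1CC(=O)C[C@]2(CC)[C@@H](O[C@@H]3C[C@H](C)CC[C@H]3C(C)C)OC(=O)[C@]12C | intermediate (not isolated)
11 | (3S,3aS,7aR)-3a-ethyl-7a-methyl-3-[(1R,2S,5R)-menthyloxy]-3a,4-dihydro-2-benzofuran-1,5(3H,7aH)-dione; in target numbering C4 ketone, C3a=C7a, C7 (R) with methyl α, C6 (S) with ethyl α, menthyloxy cis to ethyl | O=C1C=C[C@@]2(C)C(=O)O[C@H](O[C@@H]3C[C@H](C)CC[C@H]3C(C)C)[C@@]2(CC)C1 | intermediate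
12 | 2-bromobut-1-ene | C=C(Br)CC | starting material
13 | but-1-en-2-ylmagnesium bromide | CCC(=C)[Mg]Br | intermediate (not isolated)
14 | trimethylsilyl enol ether (C4–OSiMe3, C3a=C4) of the lactone acetal ketone with but-1-en-2-yl α on C7a (C7a-H β) | C[Si](C)(C)OC1=C[C@H](C(=C)CC)[C@@]2(C)C(=O)O[C@H](O[C@@H]3C[C@H](C)CC[C@H]3C(C)C)[C@@]2(CC)C1 | intermediate
15 | (E)-but-2-en-1-ol | C/C=C/CO | starting material
16 | tert-butyl (E)-but-2-en-1-yl carbonate | C/C=C/COC(=O)OC(C)(C)C | intermediate
17 | lactone acetal ketone with (R)-but-3-en-2-yl β on C3a (C3a-H α) and but-1-en-2-yl α on C7a, trans | O=C1[C@@H]([C@H](C)C=C)[C@H](C(=C)CC)[C@@]2(C)C(=O)O[C@H](O[C@@H]3C[C@H](C)CC[C@H]3C(C)C)[C@@]2(CC)C1 | intermediate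
18 | trans-fused hydrindenone: ring A with C1(ethyl)=C2, C3 methyl α, C3a-H α, C7a-H β; C4 ketone; lactone acetal on C6/C7 | O=C1[C@H]2[C@H](C)C=C(CC)[C@@H]2[C@@]3(C)C(=O)O[C@H](O[C@@H]4C[C@H](C)CC[C@H]4C(C)C)[C@@]3(CC)C1 | intermediate
19 | potassium C4=C5 enolate of 18 | [K+].[O-]C1=C[C@]2(CC)[C@@H](O[C@@H]4C[C@H](C)CC[C@H]4C(C)C)OC(=O)[C@]2(C)[C@H]3C(CC)=C[C@@H](C)[C@H]13 | intermediate (not isolated)
20 | C4=C5 enol triflate of 18 | FC(F)(F)S(=O)(=O)OC1=C[C@]2(CC)[C@@H](O[C@@H]4C[C@H](C)CC[C@H]4C(C)C)OC(=O)[C@]2(C)[C@H]3C(CC)=C[C@@H](C)[C@H]13 | intermediate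
21 | C4-methyl C4=C5 alkene; tricyclic menthyl lactone acetal with all five ring stereocentres of the target | CC1=C[C@]2(CC)[C@@H](O[C@@H]4C[C@H](C)CC[C@H]4C(C)C)OC(=O)[C@]2(C)[C@H]3C(CC)=C[C@@H](C)[C@H]13 | intermediate
22 | lithium carboxylate of the C6-formyl C7-carboxylic acid (ring stereocentres as in the target) | [Li+].CCC1=C[C@@H](C)[C@@H]2C(C)=C[C@@](C=O)(CC)[C@](C)(C(=O)[O-])[C@@H]12 | intermediate (not isolated)
23 | hydroxy lactone (lactol between the C7 carboxyl and the C6 formyl group, both lactol epimers) | CC1=C[C@]2(CC)C(O)OC(=O)[C@]2(C)[C@H]3C(CC)=C[C@@H](C)[C@H]13 | intermediate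
24 | allyl ester of the C6-formyl acid (ring stereocentres as in the target) | CCC1=C[C@@H](C)[C@@H]2C(C)=C[C@@](C=O)(CC)[C@](C)(C(=O)OCC=C)[C@@H]12 | intermediate
25 | 2-(triphenylphosphoranylidene)propanal | CC(C=O)=P(c1ccccc1)(c1ccccc1)c1ccccc1 | starting material
26 | allyl ester with (E)-2-methyl-3-oxoprop-1-enyl on C6 | CCC1=C[C@@H](C)[C@@H]2C(C)=C[C@@](/C=C(C)/C=O)(CC)[C@](C)(C(=O)OCC=C)[C@@H]12 | intermediate
27 | diethyl benzylphosphonate | CCOP(=O)(Cc1ccccc1)OCC | starting material
28 | sodium salt of the benzylic carbanion of 27 | [Na+].CCOP(=O)([CH-]c1ccccc1)OCC | intermediate (not isolated)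
29 | allyl ester of 30 | CCC1=C[C@@H](C)[C@@H]2C(C)=C[C@@](/C=C(C)/C=C/c3ccccc3)(CC)[C@](C)(C(=O)OCC=C)[C@@H]12 | intermediate
30 | (3R,3aS,6S,7R,7aR)-1,6-diethyl-3,4,7-trimethyl-6-[(1E,3E)-2-methyl-4-phenylbuta-1,3-dien-1-yl]-3a,6,7,7a-tetrahydro-3H-indene-7-carboxylic acid | CCC1=C[C@@H](C)[C@@H]2C(C)=C[C@@](/C=C(C)/C=C/c3ccccc3)(CC)[C@](C)(C(=O)O)[C@@H]12 | target

**Step count**

Total step count: 15.
Longest linear sequence: 13 steps (1, 2, 4, 5, 7, 8, 9, 10, 11, 12, 13, 14, 15); steps 3 and 6 are side branches.

**Steps most likely to fail**

Step 4. The cycloaddition may not start at the alkene that is fully substituted on both carbons before the diene is lost to polymerisation or hydrolysis, even under pressure. The fallback defers the C7 methyl group: it sets out from butanal 2 (with menthol 4 and diene 8) and comes back at cycloadduct 9. Butanal 2 is condensed with glyoxylic acid (morpholine, dioxane/H2O, then HCl) to 4-ethyl-5-hydroxyfuran-2(5H)-one F1, which is acetalised with 4 as in step 2 to (5S)-4-ethyl-5-menthyloxyfuran-2(5H)-one F2. This trisubstituted dienophile should add 8 thermally (toluene, 80–110 °C), again anti to the menthyloxy group, to give the cis-fused cycloadduct without the C7 methyl group F3. Deprotonation of its lactone α-CH at C7 with LiN(iPr)2 (THF, –78 °C; the β-amino group is a poor leaving group) and methylation with MeI on the convex face, which keeps the lactone cis-fused, gives 9; the acid work-up of step 4 then leads to 11.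

Step 7. The allylation may give the linear product, may alkylate C5 after proton transfer between enolate and product, or may suffer from a mismatch between catalyst control at C3 and substrate control at C3a. The fallback forms the C2–C3 bond instead of the C3–C3a bond under substrate control: it sets out from silyl enol ether 14 and comes back at ketone 17. Mukaiyama aldol addition of 14 to acetaldehyde (BF3·OEt2, CH2Cl2, –78 °C) gives the C3a-(1-hydroxyethyl) ketone F4. Mesylation and elimination (MeSO2Cl, Et3N; then 1,8-diazabicyclo[5.4.0]undec-7-ene) give the (E)-ethylidene ketone F5. In F5 allylic 1,3-strain with the exocyclic methyl group forces the C7a alkenyl group axial, so that CH2=CHMgBr with CuBr·SMe2 and Me3SiCl (THF, –78 °C) should add to the β-face of the exocyclic alkene and give the (R)-configured C3. Hydrolysis of the enol ether and base equilibration of C3a to the trans isomer give 17.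

Step 13. The stabilised ylide may add too slowly to the aldehyde on quaternary C6, next to quaternary C7, so that decomposition at 110 °C competes. The fallback uses the more nucleophilic phosphonate carbanion and adjusts the oxidation state afterwards: it sets out from aldehyde 24 and comes back at enal 26. Horner–Wadsworth–Emmons reaction of 24 with triethyl 2-phosphonopropionate (NaH, THF, 65 °C) gives the ethyl (E)-2-methylpropenoate F6. Reduction with iBu2AlH (CH2Cl2, –78 °C) gives the allylic alcohol F7; the allyl ester on C7, flanked by two fully substituted carbons, is expected to survive. Oxidation with MnO2 (CH2Cl2, 25 °C) gives 26.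

**Further compounds**

F1 | step 4 | 4-ethyl-5-hydroxyfuran-2(5H)-one (racemic lactol) | CCC1=CC(=O)OC1O
F2 | step 4 | (5S)-4-ethyl-5-[(1R,2S,5R)-menthyloxy]furan-2(5H)-one | CCC1=CC(=O)O[C@@H]1O[C@@H]2C[C@H](C)CC[C@H]2C(C)C
F3 | step 4 | cycloadduct without the C7 methyl group (C7-H α, cis-fused lactone acetal, C7a dimethylamino, C3a=C4 silyl enol ether) | CN(C)C1C=C(O[Si](C)(C)C(C)(C)C)C[C@]2(CC)[C@@H](O[C@@H]3C[C@H](C)CC[C@H]3C(C)C)OC(=O)[C@H]12
F4 | step 7 | C3a-(1-hydroxyethyl) ketone (carbinol epimers; C3a trans to the C7a alkenyl group) | O=C1[C@@H](C(C)O)[C@H](C(=C)CC)[C@@]2(C)C(=O)O[C@H](O[C@@H]3C[C@H](C)CC[C@H]3C(C)C)[C@@]2(CC)C1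
F5 | step 7 | (E)-C3a-ethylidene ketone | O=C1/C(=C/C)[C@H](C(=C)CC)[C@@]2(C)C(=O)O[C@H](O[C@@H]3C[C@H](C)CC[C@H]3C(C)C)[C@@]2(CC)C1
F6 | step 13 | allyl ester with ethyl (E)-2-methylpropenoate on C6 | CCC1=C[C@@H](C)[C@@H]2C(C)=C[C@@](/C=C(C)/C(=O)OCC)(CC)[C@](C)(C(=O)OCC=C)[C@@H]12
F7 | step 13 | allyl ester with (E)-3-hydroxy-2-methylprop-1-enyl on C6 | CCC1=C[C@@H](C)[C@@H]2C(C)=C[C@@](/C=C(C)/CO)(CC)[C@](C)(C(=O)OCC=C)[C@@H]12
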